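The C2-symmetric dioxane is cut at its four C–O bonds into two identical 6α-hydroxy-7-oxoabietane halves, and each half rests on closing ring B across C5–C6. The key step exploits the prochiral quaternary C10 of a ring A cyclohexadienone, which carries methyl, aromatic ring C and two enantiotopic enone arms: a chiral carbene turns the C6 aldehyde into an acyl anion that adds to C5 of one arm, closing ring B, fixing C10 and installing the C6 oxygen in one operation. Its precursor is an achiral 4-aryl-4-methylcyclohexa-2,5-dienone whose aryl group bears an ortho 2-oxoethyl chain.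

Key step: step 8

Assumption: abietane numbering is used for all tricyclic compounds; the aminoindanol triazolium enantiomer is chosen to select the enone arm that gives the C10 configuration drawn, both antipodes being equally available and the sense checked in a pilot run.

**Step 1**
Reactants: 1 methyl 4-bromo-2-methoxybenzoate
Product: 3 2-(4-bromo-2-methoxyphenyl)propan-2-ol, via aryl methyl ketone 2 (not isolated)
Conditions: MeMgBr (2.5 equiv), THF, 0 °C → rt; aq. NH4Cl
Reagents that add atoms: methylmagnesium bromide, C[Mg]Br
Why: Double Grignard addition to the ester through ketone 2 should give the tertiary carbinol, the aryl bromide being inert to MeMgBr at or below room temperature.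

**Step 2**
Reactants: 3 2-(4-bromo-2-methoxyphenyl)propan-2-ol
Product: 4 4-bromo-2-methoxy-1-(propan-2-yl)benzene
Conditions: Et3SiH (2.5 equiv), CF3CO2H, CH2Cl2, 0 °C → rt
Reagents that add atoms: none
Why: Ionic hydrogenation: CF3CO2H ionises the tertiary benzylic alcohol to a cation stabilised by the ortho methoxy group and Et3SiH delivers hydride, so the isopropyl group forms without touching the aryl bromide.

**Step 3**
Reactants: 4 4-bromo-2-methoxy-1-(propan-2-yl)benzene; 5 4-methylcyclohex-2-en-1-one (racemic)
Product: 6 4-[3-methoxy-4-(propan-2-yl)phenyl]-4-methylcyclohex-2-en-1-one (racemic)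
Conditions: Pd2(dba)3 (2.5 mol %), P(t-Bu)3·HBF4 (6 mol %), Cs2CO3, toluene, 80 °C
Reagents that add atoms: none
Why: Pd-catalysed γ-arylation of an enone: Cs2CO3 forms the extended dienolate of 5 by removing the tertiary γ-hydrogen and the bulky-phosphine arylpalladium bromide couples at the γ-carbon, creating the quaternary carbon (later C10) as a racemate that becomes prochiral again in step 4.

**Step 4**
Reactants: 6 4-[3-methoxy-4-(propan-2-yl)phenyl]-4-methylcyclohex-2-en-1-one
Product: 8 4-[3-methoxy-4-(propan-2-yl)phenyl]-4-methylcyclohexa-2,5-dien-1-one, via trimethylsilyl dienol ether 7 (not isolated)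
Conditions: LiN(i-Pr)2, Me3SiCl, THF, −78 °C; then Pd(OAc)2 (10 mol %), O2 (1 atm), DMSO, rt
Reagents that add atoms: none
Why: Saegusa–Ito dehydrogenation: kinetic deprotonation at the only enolisable position (the α' methylene, the γ-carbon being quaternary) gives the cross-conjugated silyl dienol ether 7, which divalent palladium oxidises to the dienone with O2 as terminal oxidant, a method chosen over quinone oxidants to spare the electron-rich isopropylanisole.

**Step 5**
Reactants: 8 4-[3-methoxy-4-(propan-2-yl)phenyl]-4-methylcyclohexa-2,5-dien-1-one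
Product: 9 4-[2-bromo-5-methoxy-4-(propan-2-yl)phenyl]-4-methylcyclohexa-2,5-dien-1-one
Conditions: NBS (1.05 equiv), MeCN, 0 °C → rt
Reagents that add atoms: N-bromosuccinimide, O=C1CCC(=O)N1Br
Why: Electrophilic aromatic bromination should go para to the methoxy group, because the only other methoxy-activated free position lies between the methoxy group and the quaternary carbon and the dienone double bonds are electron-poor.

**Step 6**
Reactants: 9 4-[2-bromo-5-methoxy-4-(propan-2-yl)phenyl]-4-methylcyclohexa-2,5-dien-1-one; 10 (E)-2-ethoxyvinylboronic acid pinacol ester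
Product: 11 4-{2-[(E)-2-ethoxyethenyl]-5-methoxy-4-(propan-2-yl)phenyl}-4-methylcyclohexa-2,5-dien-1-one
Conditions: Pd(OAc)2 (5 mol %), SPhos (10 mol %), K3PO4, dioxane/H2O (5:1), 80 °C
Reagents that add atoms: none
Why: Suzuki–Miyaura coupling: the SPhos-ligated catalyst suits a bromide flanked by a quaternary carbon, the alkenyl boronate transfers with retention of the E geometry, and the phosphate base is mild enough for the dienone.

**Step 7**
Reactants: 11 4-{2-[(E)-2-ethoxyethenyl]-5-methoxy-4-(propan-2-yl)phenyl}-4-methylcyclohexa-2,5-dien-1-one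
Product: 12 2-[4-methoxy-2-(1-methyl-4-oxocyclohexa-2,5-dien-1-yl)-5-(propan-2-yl)phenyl]acetaldehyde
Conditions: 2 M HCl/THF (1:4), 0 °C → rt; used at once
Reagents that add atoms: water, O
Why: Acid hydrolysis of the enol ether (C-protonation, hydration, loss of ethanol) should unveil the arylacetaldehyde under conditions too mild for a dienone–phenol rearrangement, the enol ether 11 serving as the storable form of the sensitive precursor.

**Step 8**
Reactants: 12 2-[4-methoxy-2-(1-methyl-4-oxocyclohexa-2,5-dien-1-yl)-5-(propan-2-yl)phenyl]acetaldehyde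
Product: 13 12-methoxy-18,19-dinor-5β-abieta-1,8,11,13-tetraene-3,6-dione (rings A and B cis-fused; H-5 and the C10 methyl both β)
Conditions: cis-2-(pentafluorophenyl)-4,5a,6,10b-tetrahydroindeno[2,1-b][1,2,4]triazolo[4,3-d][1,4]oxazin-2-ium tetrafluoroborate (20 mol %, of the handedness that gives 13), KN(SiMe3)2 (18 mol %), toluene (0.02 M), rt
Reagents that add atoms: none
Why: The carbene released from the triazolium adds to the aldehyde carbon C6 and proton transfer gives the enaminol (acyl-anion equivalent), whose C6 adds in conjugate fashion to C5 of one enone arm, after which protonation at C4 and loss of the carbene leave the C6 ketone (intramolecular Stetter reaction). The closest known reaction type is the carbene-catalysed desymmetrising Stetter cyclisation of 4,4-disubstituted cyclohexadienones carrying an aldehyde tether, extended here from five- to six-membered closure. Ring B closes in the 6-exo-trig mode. C10 is controlled by the catalyst alone, which selects one of the two enantiotopic arms of the achiral dienone, whereas C5 is controlled by the substrate, because the acyl carbon hangs from the aryl group on C10 and can only reach the face of C5 syn to that group, which imposes the cis ring fusion. The step needs attack by the acyl carbon C6 and not by the enolisable benzylic C7 (aldol or five-membered Michael closure); the electron-poor N-C6F5 carbene, the absence of base beyond the catalyst loading and high dilution favour the enaminol pathway, and the fully substituted C10 excludes γ-deprotonation or aromatisation of the dienone.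

**Step 9**
Reactants: 13 12-methoxy-18,19-dinor-5β-abieta-1,8,11,13-tetraene-3,6-dione
Product: 14 6,6-ethylenedioxy-12-methoxy-18,19-dinor-5β-abieta-1,8,11,13-tetraen-3-one
Conditions: Me3SiOCH2CH2OSiMe3, Me3SiOTf (5 mol %), CH2Cl2, −78 → −20 °C
Reagents that add atoms: 1,2-bis(trimethylsilyloxy)ethane, C[Si](C)(C)OCCO[Si](C)(C)C
Why: Silyl triflate-catalysed ketalisation should protect the saturated C6 ketone selectively because the conjugated C3 enone is far less electrophilic, and masking C6 removes the acidic C7 and C5 hydrogens that would otherwise be alkylated before C4 in step 10.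

**Step 10**
Reactants: 14 6,6-ethylenedioxy-12-methoxy-18,19-dinor-5β-abieta-1,8,11,13-tetraen-3-one
Product: 16 6,6-ethylenedioxy-12-methoxy-5β-abieta-1,8,11,13-tetraen-3-one, via 4-monomethyl ketone 15 (not isolated)
Conditions: LiN(i-Pr)2, THF, −78 °C, MeI; then second charge of LiN(i-Pr)2, MeI, DMPU, −78 → 0 °C
Reagents that add atoms: iodomethane, CI
Why: Enolate alkylation: with C6 masked and no γ-hydrogen on the enone (C10 is quaternary) only the α' carbon C4 can be deprotonated, so two deprotonation–methylation cycles through 15 should install the gem-dimethyl group without creating a lasting stereocentre.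

**Step 11**
Reactants: 16 6,6-ethylenedioxy-12-methoxy-5β-abieta-1,8,11,13-tetraen-3-one
Product: 17 6,6-ethylenedioxy-12-methoxy-5β-abieta-8,11,13-trien-3-one
Conditions: H2 (1 atm), palladium on carbon (10%), EtOAc, rt
Reagents that add atoms: none
Why: Heterogeneous hydrogenation of the disubstituted conjugated C1=C2 bond should be fast and chemoselective, leaving arene, ketal and the hindered C3 ketone untouched.

**Step 12**
Reactants: 17 6,6-ethylenedioxy-12-methoxy-5β-abieta-8,11,13-trien-3-one
Product: 20 12-methoxy-5β-abieta-8,11,13-trien-6-one, via hydrazone 18 (not isolated), via deoxygenated ketal 19 (not isolated)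
Conditions: N2H4·H2O, KOH, diethylene glycol, 130 → 210 °C; then 2 M HCl, THF, 50 °C, argon
Reagents that add atoms: water, O
Why: Wolff–Kishner reduction removes the neopentyl C3 carbonyl through hydrazone 18 under conditions that ketal and aryl ether tolerate, and aqueous acid then hydrolyses the dioxolane of 19 to the C6 ketone, the C5 configuration being irrelevant because step 13 erases it.

**Step 13**
Reactants: 20 12-methoxy-5β-abieta-8,11,13-trien-6-one
Product: 22 6-hydroxy-12-methoxyabieta-5,8,11,13-tetraen-7-one (diosphenol), via 7-hydroperoxy ketone 21 (not isolated)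
Conditions: KOt-Bu, O2 (1 atm), t-BuOH/THF, 0 °C → rt; cold dilute HCl work-up
Reagents that add atoms: dioxygen, O=O
Why: Base-mediated autoxidation: the benzylic, styrene-like enolate toward C7 traps O2 to give hydroperoxide 21, which loses water (Kornblum–DeLaMare fragmentation) to the 6,7-dione, and this enolises toward C5 to the conjugated diosphenol, removing the provisional cis stereocentre at C5.

**Step 14**
Reactants: 22 6-hydroxy-12-methoxyabieta-5,8,11,13-tetraen-7-one
Product: 24 6α-hydroxy-12-methoxyabieta-8,11,13-trien-7-one (H-5α), via 6β-hydroxy ketone 23 (not isolated)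
Conditions: H2 (20 bar), palladium on carbon (10%), EtOAc, rt; filter; then DBU (cat.), degassed CH2Cl2, rt, argon
Reagents that add atoms: none
Why: Heterogeneous hydrogenation of the enone-type C5=C6 bond should deliver hydrogen syn to the α face because the β face is screened by the axial C10 and C4β methyl groups, which sets H-5α (trans ring fusion) and gives the axial 6β-ol 23, and base-mediated enolisation toward the C7 ketone then moves the hydroxyl to the equatorial 6α position away from the two syn-axial methyl groups.

**Step 15**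
Reactants: 24 6α-hydroxy-12-methoxyabieta-8,11,13-trien-7-one (two molecules)
Product: 27 CNP0327150.1 (the 6α,7β:7'β,6'α-linked dioxane dimer), via silyl ether 25 (not isolated), via open-chain mono-ether 26 (not isolated)
Conditions: Me3SiCl, imidazole, CH2Cl2, 0 °C; filter; then Et3SiH (3 equiv), Me3SiOTf (0.3 equiv), CH2Cl2 (0.5 M), −78 → −40 °C
Reagents that add atoms: none
Why: Reductive etherification (ketone plus silyl ether plus hydrosilane under silyl triflate catalysis) run twice, first between two molecules of 25 and then as a six-membered ring closure of 26: each C7 oxocarbenium ion is stabilised by the para methoxy group and should take hydride axially from the α face, so both new C7–O bonds end equatorial (7β) and the all-trans dioxane results, while the pairing of a C6 oxygen with a C7 carbon is the only one that can close the ring.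

**Compound list**

1 | methyl 4-bromo-2-methoxybenzoate | COC(=O)c1ccc(Br)cc1OC | starting material
2 | 1-(4-bromo-2-methoxyphenyl)ethan-1-one (formed in the flask) | CC(=O)c1ccc(Br)cc1OC | intermediate
3 | 2-(4-bromo-2-methoxyphenyl)propan-2-ol | CC(C)(O)c1ccc(Br)cc1OC | intermediate
4 | 4-bromo-2-methoxy-1-(propan-2-yl)benzene | COc1cc(Br)ccc1C(C)C | intermediate
5 | 4-methylcyclohex-2-en-1-one (racemic) | CC1CCC(=O)C=C1 | starting material
6 | 4-[3-methoxy-4-(propan-2-yl)phenyl]-4-methylcyclohex-2-en-1-one (racemic) | COc1cc(C2(C)CCC(=O)C=C2)ccc1C(C)C | intermediate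
7 | trimethylsilyl dienol ether of 6, 1-(trimethylsilyloxy)-4-aryl-4-methylcyclohexa-1,5-diene (formed in the flask) | COc1cc(C2(C)CC=C(O[Si](C)(C)C)C=C2)ccc1C(C)C | intermediate
8 | 4-[3-methoxy-4-(propan-2-yl)phenyl]-4-methylcyclohexa-2,5-dien-1-one | COc1cc(C2(C)C=CC(=O)C=C2)ccc1C(C)C | intermediate
9 | 4-[2-bromo-5-methoxy-4-(propan-2-yl)phenyl]-4-methylcyclohexa-2,5-dien-1-one | COc1cc(C2(C)C=CC(=O)C=C2)c(Br)cc1C(C)C | intermediate
10 | (E)-2-ethoxyvinylboronic acid pinacol ester | CCO/C=C/B1OC(C)(C)C(C)(C)O1 | starting material
11 | 4-{2-[(E)-2-ethoxyethenyl]-5-methoxy-4-(propan-2-yl)phenyl}-4-methylcyclohexa-2,5-dien-1-one | CCO/C=C/c1cc(C(C)C)c(OC)cc1C1(C)C=CC(=O)C=C1 | intermediate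
12 | 2-[4-methoxy-2-(1-methyl-4-oxocyclohexa-2,5-dien-1-yl)-5-(propan-2-yl)phenyl]acetaldehyde (achiral key-step precursor) | COc1cc(C2(C)C=CC(=O)C=C2)c(CC=O)cc1C(C)C | intermediate
13 | 12-methoxy-18,19-dinor-5β-abieta-1,8,11,13-tetraene-3,6-dione (cis-fused; H-5β, 10β-methyl) | COc1cc2c(cc1C(C)C)CC(=O)[C@@H]1CC(=O)C=C[C@]21C | intermediate
14 | 6,6-ethylenedioxy-12-methoxy-18,19-dinor-5β-abieta-1,8,11,13-tetraen-3-one | COc1cc2c(cc1C(C)C)CC3(OCCO3)[C@@H]1CC(=O)C=C[C@]21C | intermediate
15 | 4-monomethyl derivative of 14, C4 epimers (formed in the flask) | COc1cc2c(cc1C(C)C)CC3(OCCO3)[C@@H]1C(C)C(=O)C=C[C@]21C | intermediate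
16 | 6,6-ethylenedioxy-12-methoxy-5β-abieta-1,8,11,13-tetraen-3-one | COc1cc2c(cc1C(C)C)CC3(OCCO3)[C@@H]1C(C)(C)C(=O)C=C[C@]21C | intermediate
17 | 6,6-ethylenedioxy-12-methoxy-5β-abieta-8,11,13-trien-3-one | COc1cc2c(cc1C(C)C)CC3(OCCO3)[C@@H]1C(C)(C)C(=O)CC[C@]21C | intermediate
18 | C3 hydrazone of 17 (formed in the flask) | COc1cc2c(cc1C(C)C)CC3(OCCO3)[C@@H]1C(C)(C)C(=NN)CC[C@]21C | intermediate
19 | 6,6-ethylenedioxy-12-methoxy-5β-abieta-8,11,13-triene (formed in the flask) | COc1cc2c(cc1C(C)C)CC3(OCCO3)[C@@H]1C(C)(C)CCC[C@]21C | intermediate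
20 | 12-methoxy-5β-abieta-8,11,13-trien-6-one | COc1cc2c(cc1C(C)C)CC(=O)[C@@H]1C(C)(C)CCC[C@]21C | intermediate
21 | 7-hydroperoxy-12-methoxy-5β-abieta-8,11,13-trien-6-one, C7 epimers (formed in the flask) | COc1cc2c(cc1C(C)C)C(OO)C(=O)[C@@H]1C(C)(C)CCC[C@]21C | intermediate
22 | 6-hydroxy-12-methoxyabieta-5,8,11,13-tetraen-7-one (diosphenol; 10β-methyl) | COc1cc2c(cc1C(C)C)C(=O)C(O)=C1C(C)(C)CCC[C@]21C | intermediate
23 | 6β-hydroxy-12-methoxyabieta-8,11,13-trien-7-one (H-5α, axial hydroxyl; formed in the flask) | COc1cc2c(cc1C(C)C)C(=O)[C@@H](O)[C@H]1C(C)(C)CCC[C@]21C | intermediate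
24 | 6α-hydroxy-12-methoxyabieta-8,11,13-trien-7-one (H-5α, H-6β, 10β-methyl) | COc1cc2c(cc1C(C)C)C(=O)[C@H](O)[C@H]1C(C)(C)CCC[C@]21C | intermediate
25 | 12-methoxy-6α-(trimethylsilyloxy)abieta-8,11,13-trien-7-one (formed in the flask) | COc1cc2c(cc1C(C)C)C(=O)[C@H](O[Si](C)(C)C)[C@H]1C(C)(C)CCC[C@]21C | intermediate
26 | 12-methoxy-7β-[(12-methoxy-7-oxoabieta-8,11,13-trien-6α-yl)oxy]-6α-(trimethylsilyloxy)abieta-8,11,13-triene (H-7α; formed in the flask) | COc1cc2c(cc1C(C)C)[C@@H](O[C@H]3C(=O)c4cc(C(C)C)c(OC)cc4[C@@]4(C)CCCC(C)(C)[C@H]34)[C@H](O[Si](C)(C)C)[C@H]1C(C)(C)CCC[C@]21C | intermediate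
27 | CNP0327150.1: two 12-methoxyabieta-8,11,13-triene units joined 6α-O-7'β and 7β-O-6'α through a 1,4-dioxane trans-fused to both rings B (each half H-5α, H-6β, H-7α, 10β-methyl) | COc1cc2c(cc1C(C)C)[C@H]1O[C@H]3[C@H](O[C@@H]1[C@H]1C(C)(C)CCC[C@]21C)c1cc(C(C)C)c(OC)cc1[C@@]1(C)CCCC(C)(C)[C@H]31 | target

**Step count**

Total step count: 15. Longest linear sequence: 15 steps (1 → 27); the commercial compounds 5 and 10 enter at steps 3 and 6.

**Steps most likely to fail**

Step 8. Enolisation of the benzylic aldehyde may outpace enaminol formation and lead to aldol oligomers or to a five-membered Michael closure through C7, and the six-membered acyl addition may be slow or discriminate poorly between the two arms. The fallback replaces the carbene-bound acyl anion by a nitronate and sets out from aldehyde 12. Condensation with NH2OH·HCl/NaOAc should give the aldoxime F1, and oxidation with NaBO3·4H2O in AcOH the 2-nitroethyl dienone F2. A cinchona-derived bifunctional thiourea (the pseudo-enantiomer chosen for the required C10 configuration) should then promote the desymmetrising 6-exo intramolecular nitro-Michael addition of C6 to C5, giving the cis-fused nitro tricycle F3. An oxidative Nef reaction (KOt-Bu, then buffered KHSO5) converts the C6 nitro group into the ketone, and the route is rejoined at 13.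

Step 14. Hydrogen delivery to the tetrasubstituted C5=C6 bond, which lies between two quaternary carbons, may be slow or poorly face-selective; the aryl ketone may be over-reduced, or the diosphenol may tautomerise to the cis dione before it is reduced. The fallback sets out from diosphenol 22 and removes the C6 oxygen temporarily. Tf2O/pyridine should give the enol triflate F4, and Pd(OAc)2/PPh3 with HCO2H/Bu3N in DMF the enone 12-methoxyabieta-5,8,11,13-tetraen-7-one F5. Dissolving-metal reduction (Li, NH3, THF, one equivalent of t-BuOH, −78 °C; NH4Cl) should set H-5α by axial protonation at C5 and give 12-methoxyabieta-8,11,13-trien-7-one F6. Enolate hydroxylation (LiN(SiMe3)2, −78 °C, then 2-(phenylsulfonyl)-3-phenyloxaziridine) should then occur on the open α face of C6, and the route is rejoined at 24.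

Step 15. Direct hydride reduction of the activated aryl ketone, reductive cleavage of the first-formed para-methoxybenzylic ether, or linear oligomerisation may outrun the ring-closing second etherification. The fallback sets out from ketol 24 and separates C–O bond formation from reduction. Acid-catalysed dehydrative dimerisation of the acyloin (TsOH, toluene, reflux with azeotropic water removal, argon) should give the bis-enol-ether 1,4-dioxin F7. Ionic hydrogenation (Et3SiH, CF3CO2H, CH2Cl2, −20 °C) then reduces both C6=C7 bonds: reversible protonation at C6 should favour the oxocarbenium ion with the equatorial C6–O bond, and axial hydride capture at C7 from the α face gives 27 directly.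

**Further compounds**

F1 | step 8 | 2-[4-methoxy-2-(1-methyl-4-oxocyclohexa-2,5-dien-1-yl)-5-(propan-2-yl)phenyl]acetaldehyde oxime | COc1cc(C2(C)C=CC(=O)C=C2)c(CC=NO)cc1C(C)C
F2 | step 8 | 4-[5-methoxy-2-(2-nitroethyl)-4-(propan-2-yl)phenyl]-4-methylcyclohexa-2,5-dien-1-one | COc1cc(C2(C)C=CC(=O)C=C2)c(CC[N+](=O)[O-])cc1C(C)C
F3 | step 8 | 12-methoxy-6-nitro-18,19-dinor-5β-abieta-1,8,11,13-tetraen-3-one (C6 epimers) | COc1cc2c(cc1C(C)C)CC([N+](=O)[O-])[C@@H]1CC(=O)C=C[C@]21C
F4 | step 14 | 12-methoxy-7-oxoabieta-5,8,11,13-tetraen-6-yl trifluoromethanesulfonate | COc1cc2c(cc1C(C)C)C(=O)C(OS(=O)(=O)C(F)(F)F)=C1C(C)(C)CCC[C@]21C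
F5 | step 14 | 12-methoxyabieta-5,8,11,13-tetraen-7-one | COc1cc2c(cc1C(C)C)C(=O)C=C1C(C)(C)CCC[C@]21C
F6 | step 14 | 12-methoxyabieta-8,11,13-trien-7-one (H-5α) | COc1cc2c(cc1C(C)C)C(=O)C[C@H]1C(C)(C)CCC[C@]21C
F7 | step 15 | 1,4-dioxin from two units of 24, with C6=C7 enol-ether bonds in both halves (H-5α, 10β-methyl in each) | COc1cc2c(cc1C(C)C)C3=C(OC4=C(O3)[C@H]5C(C)(C)CCC[C@]5(C)c5cc(OC)c(C(C)C)cc54)[C@H]1C(C)(C)CCC[C@]21C
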